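## Retrosynthetic overview

1. **Feature.** In the 2,3-dihydrobenzofuran, C2 is bonded to O1 and carries the 4-oxyphenyl ring. C2 is therefore a masked para-quinone-methide cation, and the ortho-phenol can close O1–C2. A C=O placed between O1 and C2 turns this five-membered ring into a six-membered 3,4-diaryl-dihydrocoumarin. Its C4 (= furan C3) comes from asymmetric conjugate arylation of 6-chlorocoumarin.
2. **End-game.** Eight O-methyl groups are cleaved last. Before that, one palladium cascade makes indane C7a–C1 (5-exo-dig) and the exocyclic CH–C5(benzofuran) bond, and syn addition fixes the Z alkene.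
3. **Cascade partners.** These are benzofuran-5-yl boronate 12 (from chloride 11) and alkynyl aryl triflate 25.
4. **Origin of 25.** It comes from a second coumarin, 5,7-dimethoxycoumarin. Lactone O1 becomes the triflate on indane C7a and lactone C2 becomes indane C1. The trans C2/C3 pair is fixed by equilibration of lactone 21.
5. **Ring order.** Dihydrocoumarin rings (steps 4 and 11) → dihydrofuran by CO2 excision (step 6) → indane five-membered ring (step 16).

Key step: step 6

Assumption: (R)-Segphos is taken to deliver (R)-4-arylchroman-2-ones from coumarins (the CIP ranking C4a > aryl > C3 is the same in 3 and 15). If the sense proved opposite, the two ligand antipodes would be exchanged.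

## Route

### Benzofuran half (steps 1–7)

Step 1
Reactants: 1 6-chlorocoumarin; 2 3,5-dimethoxyphenylboronic acid
Product: 3 (4S)-6-chloro-4-(3,5-dimethoxyphenyl)chroman-2-one
Conditions: Rh(acac)(C2H4)2 (3 mol %), (S)-Segphos (3.3 mol %), 2 (5 equiv), dioxane/H2O 10:1, 60 °C
Reagents that add atoms: none
Why: Hayashi–Miyaura asymmetric 1,4-addition, a reaction established for coumarins with this catalyst: the aryl–rhodium species inserts the C3=C4 bond from the face left open by (S)-Segphos and so sets C4 (the later furan C3) as S, while the aryl chloride is inert to monovalent rhodium.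

Step 2
Reactants: 3 (4S)-6-chloro-4-(3,5-dimethoxyphenyl)chroman-2-one
Product: 5 methyl (3S)-3-[2-(benzyloxy)-5-chlorophenyl]-3-(3,5-dimethoxyphenyl)propanoate, via ring-opened hydroxy ester 4 (not isolated)
Conditions: K2CO3 (2.5 equiv), BnBr (1.5 equiv), MeOH/acetone 1:1, 60 °C
Reagents that add atoms: methanol, CO; benzyl bromide, BrCc1ccccc1
Why: Carbonate-promoted methanolysis of the aryl lactone, followed in the same flask by Williamson benzylation of the phenoxide, locks the open form before it can relactonise, and the non-acidic diarylmethine centre is untouched.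

Step 3
Reactants: 5 methyl (3S)-3-[2-(benzyloxy)-5-chlorophenyl]-3-(3,5-dimethoxyphenyl)propanoate; 6 4-bromoanisole
Product: 7 methyl (2RS,3S)-3-[2-(benzyloxy)-5-chlorophenyl]-3-(3,5-dimethoxyphenyl)-2-(4-methoxyphenyl)propanoate
Conditions: LiHMDS (2.3 equiv), Pd(dba)2 (2 mol %), P(t-Bu)3 (2 mol %), 6 (1.2 equiv), toluene, 25 °C
Reagents that add atoms: none
Why: Buchwald–Hartwig α-arylation of the lithium ester enolate: at room temperature zerovalent palladium inserts into the C–Br bond of 6 much faster than into the electron-rich C–Cl bond of 5, steric crowding stops a second arylation, and the new α-centre, formed without control, is levelled in step 4 and erased in step 6.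

Step 4
Reactants: 7 methyl (2RS,3S)-3-[2-(benzyloxy)-5-chlorophenyl]-3-(3,5-dimethoxyphenyl)-2-(4-methoxyphenyl)propanoate
Product: 9 (3S,4S)-6-chloro-4-(3,5-dimethoxyphenyl)-3-(4-methoxyphenyl)chroman-2-one, via debenzylated hydroxy ester 8 (not isolated)
Conditions: BCl3 (2 equiv), C6HMe5 (3 equiv), CH2Cl2, −78 °C; then p-TsOH·H2O (10 mol %), toluene, 110 °C; then DBU (20 mol %), 25 °C
Reagents that add atoms: none
Why: Lewis-acid debenzylation with a cation scavenger spares the C–Cl bond (at risk under hydrogenolysis) and the methyl ethers, acid-catalysed transesterification closes the lactone, and DBU epimerises the acidic C3–H so that thermodynamic control should give the trans (3S,4S) isomer.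

Step 5
Reactants: 9 (3S,4S)-6-chloro-4-(3,5-dimethoxyphenyl)-3-(4-methoxyphenyl)chroman-2-one
Product: 10 (2S,3S)-3-(5-chloro-2-hydroxyphenyl)-3-(3,5-dimethoxyphenyl)-2-(4-methoxyphenyl)propanoic acid
Conditions: LiOH (2.2 equiv), THF/H2O 3:1, 0 → 25 °C; then 1 M HCl to pH 4 at 0 °C, extraction, used at once
Reagents that add atoms: lithium hydroxide, [Li+].[OH-]
Why: Saponification of the phenolic lactone is fast, the carboxylate formed resists α-deprotonation so C2 stays S, and cold acidification only to pH 4 leaves the hydroxy acid open long enough for immediate use.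

Step 6
Reactants: 10 (2S,3S)-3-(5-chloro-2-hydroxyphenyl)-3-(3,5-dimethoxyphenyl)-2-(4-methoxyphenyl)propanoic acid
Product: 11 (2S,3S)-5-chloro-3-(3,5-dimethoxyphenyl)-2-(4-methoxyphenyl)-2,3-dihydro-1-benzofuran
Conditions: graphite anode, Pt cathode, undivided cell, constant current (5 mA cm−2, 2.2 F mol−1), 2,4,6-collidine (1.5 equiv), n-Bu4NPF6 (0.1 M), 3 Å MS, CH2Cl2/HFIP 9:1, 0 °C
Reagents that add atoms: none
Why: Proposed new method: collidine is strong enough to ionise the carboxylic acid but not the phenol, so the anode removes one electron from the 4-methoxyphenylacetate unit, CO2 leaves irreversibly, and the secondary 4-methoxybenzylic radical, far easier to oxidise than anything else present, gives up a second electron to become an O-methylated para-quinone-methide cation. The closest known reaction type is the Hofer–Moest (non-Kolbe) anodic decarboxylative etherification of arylacetic and tertiary acids with alcohols, intramolecular alcohol capture included, whereas capture by a free ortho-phenol, and with it the net excision of the lactone carbonyl of 9, has not been shown. The dihydrofuran closes by 5-exo-trig attack of the phenolic oxygen on the planar cationic carbon, which forms O1–C2. Because that carbon is planar the α-configuration of 10 is lost, and C2 is set by 1,2-induction from C3, whose 3,5-dimethoxyphenyl group covers one face so that the 4-methoxyphenyl group should end trans (2S,3S), which is also the thermodynamic isomer reachable by re-ionisation. The step needs oxidation at the arylacetate rather than at the phenol or the dimethoxyarene: the carboxylate is the only anionic site, the phenol stays protonated and is made harder to oxidise and blocked at its para position by chlorine, and a hole formed elsewhere can still be drained by the irreversible loss of CO2. Low temperature, a weak hindered base and a charge limit just above 2 F mol−1 are chosen to hold back proton loss from C3 and over-oxidation of 11.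

Step 7
Reactants: 11 (2S,3S)-5-chloro-3-(3,5-dimethoxyphenyl)-2-(4-methoxyphenyl)-2,3-dihydro-1-benzofuran
Product: 12 2-[(2S,3S)-3-(3,5-dimethoxyphenyl)-2-(4-methoxyphenyl)-2,3-dihydro-1-benzofuran-5-yl]-4,4,5,5-tetramethyl-1,3,2-dioxaborolane
Conditions: B2pin2 (1.5 equiv), Pd2(dba)3 (2 mol %), XPhos (8 mol %), KOAc (3 equiv), dioxane, 110 °C
Reagents that add atoms: bis(pinacolato)diboron, CC1(C)OB(OC1(C)C)B1OC(C)(C)C(C)(C)O1
Why: Miyaura borylation, in which the bulky electron-rich biarylphosphine lets zerovalent palladium insert into the electron-rich aryl chloride and the weak base KOAc leaves both benzylic stereocentres alone.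

### Alkynyl triflate half (steps 8–15)

Step 8
Reactants: 13 5,7-dimethoxycoumarin; 14 4-methoxyphenylboronic acid
Product: 15 (4R)-5,7-dimethoxy-4-(4-methoxyphenyl)chroman-2-one
Conditions: Rh(acac)(C2H4)2 (5 mol %), (R)-Segphos (5.5 mol %), 14 (8 equiv), dioxane/H2O 10:1, 60 °C
Reagents that add atoms: none
Why: The same Hayashi–Miyaura 1,4-addition with the antipodal ligand sets C4 (the later indane C3) as R; the peri methoxy group lies in the ring plane and does not cover either face, and excess boronic acid compensates for slower insertion into this donor-substituted coumarin.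

Step 9
Reactants: 15 (4R)-5,7-dimethoxy-4-(4-methoxyphenyl)chroman-2-one
Product: 17 methyl (3R)-3-[2-(benzyloxy)-4,6-dimethoxyphenyl]-3-(4-methoxyphenyl)propanoate, via ring-opened hydroxy ester 16 (not isolated)
Conditions: K2CO3 (2.5 equiv), BnBr (1.5 equiv), MeOH/acetone 1:1, 60 °C
Reagents that add atoms: methanol, CO; benzyl bromide, BrCc1ccccc1
Why: Methanolysis of the aryl lactone and Williamson benzylation of the liberated phenoxide, as in step 2, hold the chain open for enolate chemistry without touching the diarylmethine centre.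

Step 10
Reactants: 17 methyl (3R)-3-[2-(benzyloxy)-4,6-dimethoxyphenyl]-3-(4-methoxyphenyl)propanoate; 18 1-bromo-3,5-dimethoxybenzene
Product: 19 methyl (2RS,3R)-3-[2-(benzyloxy)-4,6-dimethoxyphenyl]-2-(3,5-dimethoxyphenyl)-3-(4-methoxyphenyl)propanoate
Conditions: LiHMDS (2.3 equiv), Pd(dba)2 (3 mol %), P(t-Bu)3 (3 mol %), 18 (1.2 equiv), toluene, 25 → 50 °C
Reagents that add atoms: none
Why: Buchwald–Hartwig ester α-arylation as in step 3, here without any competing halide in the enolate partner; the α-centre again forms unselectively and is corrected in step 11.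

Step 11
Reactants: 19 methyl (2RS,3R)-3-[2-(benzyloxy)-4,6-dimethoxyphenyl]-2-(3,5-dimethoxyphenyl)-3-(4-methoxyphenyl)propanoate
Product: 21 (3R,4R)-3-(3,5-dimethoxyphenyl)-5,7-dimethoxy-4-(4-methoxyphenyl)chroman-2-one, via debenzylated hydroxy ester 20 (not isolated)
Conditions: H2 (1 atm), Pd/C, EtOAc, 25 °C, filtration; then p-TsOH·H2O (10 mol %), toluene, 110 °C; then DBU (20 mol %), 25 °C
Reagents that add atoms: none
Why: Hydrogenolysis frees the phenol, acid-catalysed lactonisation closes the ring, and base equilibration of the acidic C3–H places the two aryl groups trans (the C4 aryl is held pseudoaxial by the peri methoxy group and the C3 aryl avoids it), which sets C3 (the later indane C2) as R by thermodynamic relay from C4.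

Step 12
Reactants: 21 (3R,4R)-3-(3,5-dimethoxyphenyl)-5,7-dimethoxy-4-(4-methoxyphenyl)chroman-2-one
Product: 22 (3R,4R)-3-(3,5-dimethoxyphenyl)-5,7-dimethoxy-4-(4-methoxyphenyl)chroman-2-ol (lactol, both C2 epimers)
Conditions: i-Bu2AlH (1.1 equiv), toluene, −78 °C; Rochelle salt work-up
Reagents that add atoms: none
Why: Partial reduction of a lactone with DIBAL-H at low temperature stops at the aluminium hemiacetal, and the non-basic medium leaves the α-aryl centre untouched.

Step 13
Reactants: 22 (3R,4R)-3-(3,5-dimethoxyphenyl)-5,7-dimethoxy-4-(4-methoxyphenyl)chroman-2-ol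
Product: 23 2-[(1R,2S)-4,4-dibromo-2-(3,5-dimethoxyphenyl)-1-(4-methoxyphenyl)but-3-en-1-yl]-3,5-dimethoxyphenol
Conditions: CBr4 (2 equiv), PPh3 (2 equiv), Zn dust (2 equiv), CH2Cl2, 25 °C (ylide pre-formed); then 22, 0 → 25 °C
Reagents that add atoms: carbon tetrabromide, BrC(Br)(Br)Br
Why: Ramirez dibromo-olefination (first half of the Corey–Fuchs sequence) acts on the open hydroxy-aldehyde tautomer of the lactol, as Wittig-type reagents do with lactols in general, and this weakly basic ylide is chosen because it should not enolise the configurationally labile α-aryl aldehyde.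

Step 14
Reactants: 23 2-[(1R,2S)-4,4-dibromo-2-(3,5-dimethoxyphenyl)-1-(4-methoxyphenyl)but-3-en-1-yl]-3,5-dimethoxyphenol
Product: 24 2-[(1R,2S)-2-(3,5-dimethoxyphenyl)-1-(4-methoxyphenyl)but-3-yn-1-yl]-3,5-dimethoxyphenol
Conditions: n-BuLi (3.2 equiv), THF, −78 °C; then H2O
Reagents that add atoms: none
Why: Second half of the Corey–Fuchs sequence: after deprotonation of the phenol, bromine–lithium exchange and Fritsch–Buttenberg–Wiechell rearrangement give the lithium acetylide, whose charge protects the neighbouring propargylic, benzylic C–H from deprotonation at −78 °C.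

Step 15
Reactants: 24 2-[(1R,2S)-2-(3,5-dimethoxyphenyl)-1-(4-methoxyphenyl)but-3-yn-1-yl]-3,5-dimethoxyphenol
Product: 25 2-[(1R,2S)-2-(3,5-dimethoxyphenyl)-1-(4-methoxyphenyl)but-3-yn-1-yl]-3,5-dimethoxyphenyl trifluoromethanesulfonate
Conditions: Tf2O (1.2 equiv), pyridine (3 equiv), CH2Cl2, 0 °C
Reagents that add atoms: trifluoromethanesulfonic anhydride, O=S(=O)(OS(=O)(=O)C(F)(F)F)C(F)(F)F
Why: Standard O-sulfonylation of a phenol turns the former lactone oxygen into the leaving group on the carbon that becomes indane C7a, while the alkyne and both stereocentres are inert.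

### Union and deprotection (steps 16–17)

Step 16
Reactants: 25 2-[(1R,2S)-2-(3,5-dimethoxyphenyl)-1-(4-methoxyphenyl)but-3-yn-1-yl]-3,5-dimethoxyphenyl trifluoromethanesulfonate; 12 benzofuran-5-yl pinacol boronate
Product: 26 octa-O-methyl ether of the target, (2S,3S)-3-(3,5-dimethoxyphenyl)-5-{(Z)-[(2R,3R)-2-(3,5-dimethoxyphenyl)-4,6-dimethoxy-3-(4-methoxyphenyl)-2,3-dihydro-1H-inden-1-ylidene]methyl}-2-(4-methoxyphenyl)-2,3-dihydro-1-benzofuran
Conditions: Pd(PPh3)4 (5 mol %), K3PO4 (3 equiv), dioxane/H2O 10:1, 80 °C, 12 (1.3 equiv) added slowly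
Reagents that add atoms: none
Why: Cyclocarbopalladation–Suzuki–Miyaura cascade (cyclisation–anion capture): zerovalent palladium inserts into the C–OTf bond, the cationic arylpalladium adds syn and 5-exo-dig across the tethered alkyne to form C7a–C1 and close the indane, and the vinylpalladium, which has no β-hydrogen, is intercepted by 12 with retention, so that the benzofuranyl group ends cis to C7a (Z) and the four stereocentres are only spectators.

Step 17
Reactants: 26 octa-O-methyl ether of the target
Product: 27 target, 5-[(2S,3S)-5-{(Z)-[(2R,3R)-2-(3,5-dihydroxyphenyl)-4,6-dihydroxy-3-(4-hydroxyphenyl)-2,3-dihydro-1H-inden-1-ylidene]methyl}-2-(4-hydroxyphenyl)-2,3-dihydro-1-benzofuran-3-yl]benzene-1,3-diol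
Conditions: BBr3 (24 equiv), CH2Cl2, −78 → 0 °C; inverse quench into ice-cold aqueous NaHCO3
Reagents that add atoms: none
Why: Boron tribromide cleavage of aryl methyl ethers is the usual end-game for permethylated resveratrol oligomers, benzylidene-indanes and 2,3-diaryl-dihydrobenzofurans included, and low temperature with an inverse buffered quench keeps free HBr away from the 4-alkoxystyrene-type Z alkene and from the benzylic C2–O1 bond.

## Compound list

1 | 6-chlorocoumarin | O=c1ccc2cc(Cl)ccc2o1 | starting material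
2 | 3,5-dimethoxyphenylboronic acid | COc1cc(B(O)O)cc(OC)c1 | starting material
3 | (4S)-6-chloro-4-(3,5-dimethoxyphenyl)chroman-2-one | Clc1ccc2c(c1)[C@H](c1cc(OC)cc(OC)c1)CC(=O)O2 | intermediate
4 | methyl (3S)-3-(5-chloro-2-hydroxyphenyl)-3-(3,5-dimethoxyphenyl)propanoate (not isolated) | Oc1ccc(Cl)cc1[C@H](c1cc(OC)cc(OC)c1)CC(=O)OC | intermediate
5 | methyl (3S)-3-[2-(benzyloxy)-5-chlorophenyl]-3-(3,5-dimethoxyphenyl)propanoate | Clc1ccc(OCc2ccccc2)c(c1)[C@H](c1cc(OC)cc(OC)c1)CC(=O)OC | intermediate
6 | 4-bromoanisole | COc1ccc(Br)cc1 | starting material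
7 | methyl (2RS,3S)-3-[2-(benzyloxy)-5-chlorophenyl]-3-(3,5-dimethoxyphenyl)-2-(4-methoxyphenyl)propanoate | Clc1ccc(OCc2ccccc2)c(c1)[C@H](c1cc(OC)cc(OC)c1)C(c1ccc(OC)cc1)C(=O)OC | intermediate
8 | methyl (2RS,3S)-3-(5-chloro-2-hydroxyphenyl)-3-(3,5-dimethoxyphenyl)-2-(4-methoxyphenyl)propanoate (not isolated) | Oc1ccc(Cl)cc1[C@H](c1cc(OC)cc(OC)c1)C(c1ccc(OC)cc1)C(=O)OC | intermediate
9 | (3S,4S)-6-chloro-4-(3,5-dimethoxyphenyl)-3-(4-methoxyphenyl)chroman-2-one (trans) | Clc1ccc2c(c1)[C@H](c1cc(OC)cc(OC)c1)[C@@H](c1ccc(OC)cc1)C(=O)O2 | intermediate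
10 | (2S,3S)-3-(5-chloro-2-hydroxyphenyl)-3-(3,5-dimethoxyphenyl)-2-(4-methoxyphenyl)propanoic acid | Oc1ccc(Cl)cc1[C@H](c1cc(OC)cc(OC)c1)[C@@H](c1ccc(OC)cc1)C(=O)O | intermediate
11 | (2S,3S)-5-chloro-3-(3,5-dimethoxyphenyl)-2-(4-methoxyphenyl)-2,3-dihydro-1-benzofuran (trans) | Clc1ccc2c(c1)[C@H](c1cc(OC)cc(OC)c1)[C@@H](c1ccc(OC)cc1)O2 | intermediate
12 | 2-[(2S,3S)-3-(3,5-dimethoxyphenyl)-2-(4-methoxyphenyl)-2,3-dihydro-1-benzofuran-5-yl]-4,4,5,5-tetramethyl-1,3,2-dioxaborolane | CC1(C)OB(OC1(C)C)c1ccc2c(c1)[C@H](c1cc(OC)cc(OC)c1)[C@@H](c1ccc(OC)cc1)O2 | intermediate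
13 | 5,7-dimethoxycoumarin | COc1cc(OC)c2ccc(=O)oc2c1 | starting material
14 | 4-methoxyphenylboronic acid | COc1ccc(B(O)O)cc1 | starting material
15 | (4R)-5,7-dimethoxy-4-(4-methoxyphenyl)chroman-2-one | COc1ccc([C@@H]2c3c(OC)cc(OC)cc3OC(=O)C2)cc1 | intermediate
16 | methyl (3R)-3-(2-hydroxy-4,6-dimethoxyphenyl)-3-(4-methoxyphenyl)propanoate (not isolated) | COc1ccc([C@@H](CC(=O)OC)c2c(OC)cc(OC)cc2O)cc1 | intermediate
17 | methyl (3R)-3-[2-(benzyloxy)-4,6-dimethoxyphenyl]-3-(4-methoxyphenyl)propanoate | COc1ccc([C@@H](CC(=O)OC)c2c(OC)cc(OC)cc2OCc2ccccc2)cc1 | intermediate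
18 | 1-bromo-3,5-dimethoxybenzene | COc1cc(Br)cc(OC)c1 | starting material
19 | methyl (2RS,3R)-3-[2-(benzyloxy)-4,6-dimethoxyphenyl]-2-(3,5-dimethoxyphenyl)-3-(4-methoxyphenyl)propanoate | COc1ccc([C@@H](C(C(=O)OC)c2cc(OC)cc(OC)c2)c2c(OC)cc(OC)cc2OCc2ccccc2)cc1 | intermediate
20 | methyl (2RS,3R)-2-(3,5-dimethoxyphenyl)-3-(2-hydroxy-4,6-dimethoxyphenyl)-3-(4-methoxyphenyl)propanoate (not isolated) | COc1ccc([C@@H](C(C(=O)OC)c2cc(OC)cc(OC)c2)c2c(OC)cc(OC)cc2O)cc1 | intermediate
21 | (3R,4R)-3-(3,5-dimethoxyphenyl)-5,7-dimethoxy-4-(4-methoxyphenyl)chroman-2-one (trans) | COc1ccc([C@@H]2c3c(OC)cc(OC)cc3OC(=O)[C@H]2c2cc(OC)cc(OC)c2)cc1 | intermediate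
22 | (3R,4R)-3-(3,5-dimethoxyphenyl)-5,7-dimethoxy-4-(4-methoxyphenyl)chroman-2-ol (both C2 epimers) | COc1ccc([C@@H]2c3c(OC)cc(OC)cc3OC(O)[C@H]2c2cc(OC)cc(OC)c2)cc1 | intermediate
23 | 2-[(1R,2S)-4,4-dibromo-2-(3,5-dimethoxyphenyl)-1-(4-methoxyphenyl)but-3-en-1-yl]-3,5-dimethoxyphenol | COc1ccc([C@@H]([C@@H](C=C(Br)Br)c2cc(OC)cc(OC)c2)c2c(OC)cc(OC)cc2O)cc1 | intermediate
24 | 2-[(1R,2S)-2-(3,5-dimethoxyphenyl)-1-(4-methoxyphenyl)but-3-yn-1-yl]-3,5-dimethoxyphenol | COc1ccc([C@@H]([C@@H](C#C)c2cc(OC)cc(OC)c2)c2c(OC)cc(OC)cc2O)cc1 | intermediate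
25 | 2-[(1R,2S)-2-(3,5-dimethoxyphenyl)-1-(4-methoxyphenyl)but-3-yn-1-yl]-3,5-dimethoxyphenyl trifluoromethanesulfonate | COc1ccc([C@@H]([C@@H](C#C)c2cc(OC)cc(OC)c2)c2c(OC)cc(OC)cc2OS(=O)(=O)C(F)(F)F)cc1 | intermediate
26 | octa-O-methyl ether of the target (indane 1Z,2R,3R; dihydrobenzofuran 2S,3S) | COc1ccc([C@@H]2c3c(OC)cc(OC)cc3/C(=C\c3ccc4c(c3)[C@H](c3cc(OC)cc(OC)c3)[C@@H](c3ccc(OC)cc3)O4)[C@H]2c2cc(OC)cc(OC)c2)cc1 | intermediate
27 | CNP0184753.4 (indane 1Z,2R,3R; dihydrobenzofuran 2S,3S) | Oc1ccc([C@@H]2c3c(O)cc(O)cc3/C(=C\c3ccc4c(c3)[C@H](c3cc(O)cc(O)c3)[C@@H](c3ccc(O)cc3)O4)[C@H]2c2cc(O)cc(O)c2)cc1 | target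

## Step count

- Total step count: 17.
- Longest linear sequence: 10 steps (steps 8–17, from 13).

## Steps most likely to fail

**1. Step 6 (the new method).**
- What may go wrong: electron loss may begin at the free phenol or at a dimethoxyarene instead of the arylacetate. The cation may also lose the C3 proton, which would erase that stereocentre. The product may be oxidised further.
- Fallback: it separates decarboxylation from ring closure and uses only known chemistry. It sets out from 7 and returns at 11.
- Ester 7 is saponified (LiOH, THF/MeOH/H2O, 50 °C) to the O-benzyl acid F1.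
- Classical Hofer–Moest methoxylation of F1 follows (graphite anode, Pt cathode, KOH 0.2 equiv, MeOH, 25 °C). No free phenol is present and the solvent captures the cation, which should give the benzylic methyl ether F2.
- BCl3 with pentamethylbenzene (CH2Cl2, −78 → 0 °C) then removes the benzyl group and ionises the 4-methoxybenzylic methyl ether. The freed oxygen closes the ring under thermodynamic control to trans 11.

**2. Step 16.**
- What may go wrong: transmetalation may precede ring closure, giving direct biaryl coupling. The terminal alkyne may be consumed by coupling at its C–H bond. The vinylpalladium may migrate to the neighbouring arene position or lose its geometry before capture.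
- Fallback: it avoids both the alkyne and the vinylpalladium. It sets out from 23 (with 12) and returns at 26.
- The C–Br bond of 23 trans to the chain is hydrogenolysed selectively (Bu3SnH, Pd(PPh3)4, toluene, 25 °C) to the (Z)-bromoalkene F3.
- Suzuki–Miyaura coupling of F3 with 12 (PdCl2(dppf), K3PO4, THF/H2O, 40 °C) should proceed with retention to the (Z)-styrene phenol F4.
- PhNTf2 and Cs2CO3 (DMF, 25 °C) give the (Z)-styrene triflate F5.
- An intramolecular Mizoroki–Heck reaction (Pd(OAc)2, dppp, K2CO3, DMA, 80 °C) closes the indane 5-exo-trig.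
- Syn insertion, bond rotation and syn elimination of the only β-hydrogen (C1–H) translate the Z alkene of F5 stereospecifically into the Z alkylidene of 26.

**3. Step 17.**
- What may go wrong: acid released during or after the demethylation may protonate the 4-alkoxystyrene-type alkene and cause Z-to-E isomerisation.
- Fallback: it no longer relies on carrying the geometry through and resets it afterwards. It sets out from 26 and returns at 27.
- The demethylation is taken to completion regardless of geometry, which gives 27 together with the E isomer of the target F6.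
- The mixture is irradiated at 365 nm in degassed methanol.
- The E isomer holds a planar trans-stilbene chromophore and absorbs. The twisted, cis-stilbene-like Z isomer hardly does. As in the classical photochemical trans-to-cis isomerisation of stilbenoids, the photostationary state should therefore be enriched in 27.
- 27 is separated by reversed-phase chromatography and F6 is recycled.

Further compounds
F1 | step 6 | (2RS,3S)-3-[2-(benzyloxy)-5-chlorophenyl]-3-(3,5-dimethoxyphenyl)-2-(4-methoxyphenyl)propanoic acid | Clc1ccc(OCc2ccccc2)c(c1)[C@H](c1cc(OC)cc(OC)c1)C(c1ccc(OC)cc1)C(=O)O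
F2 | step 6 | 1-(benzyloxy)-4-chloro-2-[(1S,2RS)-1-(3,5-dimethoxyphenyl)-2-methoxy-2-(4-methoxyphenyl)ethyl]benzene | Clc1ccc(OCc2ccccc2)c(c1)[C@H](c1cc(OC)cc(OC)c1)C(OC)c1ccc(OC)cc1
F3 | step 16 | 2-[(1R,2S,3Z)-4-bromo-2-(3,5-dimethoxyphenyl)-1-(4-methoxyphenyl)but-3-en-1-yl]-3,5-dimethoxyphenol | COc1ccc([C@@H]([C@@H](/C=C\Br)c2cc(OC)cc(OC)c2)c2c(OC)cc(OC)cc2O)cc1
F4 | step 16 | 2-{(1R,2R,3Z)-2-(3,5-dimethoxyphenyl)-4-[(2S,3S)-3-(3,5-dimethoxyphenyl)-2-(4-methoxyphenyl)-2,3-dihydro-1-benzofuran-5-yl]-1-(4-methoxyphenyl)but-3-en-1-yl}-3,5-dimethoxyphenol | COc1ccc([C@@H]([C@@H](/C=C\c2ccc3c(c2)[C@H](c2cc(OC)cc(OC)c2)[C@@H](c2ccc(OC)cc2)O3)c2cc(OC)cc(OC)c2)c2c(OC)cc(OC)cc2O)cc1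
F5 | step 16 | trifluoromethanesulfonate of F4 | COc1ccc([C@@H]([C@@H](/C=C\c2ccc3c(c2)[C@H](c2cc(OC)cc(OC)c2)[C@@H](c2ccc(OC)cc2)O3)c2cc(OC)cc(OC)c2)c2c(OC)cc(OC)cc2OS(=O)(=O)C(F)(F)F)cc1
F6 | step 17 | E isomer of the target (indane 1E,2R,3R; dihydrobenzofuran 2S,3S) | Oc1ccc([C@@H]2c3c(O)cc(O)cc3/C(=C/c3ccc4c(c3)[C@H](c3cc(O)cc(O)c3)[C@@H](c3ccc(O)cc3)O4)[C@H]2c2cc(O)cc(O)c2)cc1
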